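**Retrosynthetic overview**

1. Endgame (elemane locants: carbocycle C5–C10; C10 = quaternary carbon with methyl C14 and vinyl C1=C2; C5 carries C4(=C3H2)–C15H2OH; γ-lactone O–C6/C7–C11(=C13H2)–C12=O; acyloxy group on C8; C9 = ring CH2): C8–O acylation with an acid made from (R)-3-hydroxy-γ-butyrolactone, C11=C13 by aminomethylation/elimination, C8–OH from a C8 ketone.
2. Both alkenyl groups on C10 and C5 are retrons of one temporary oxane ring C1–C10–C5–C4–C15–O (lactol at C1, ketone at C4); a twofold Wittig methylenation opens it to C1=C2 and C4(=C3H2)–C15H2OH.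
3. Key disconnection: C9–C10 and C5–C6 in one Diels–Alder reaction between the 1,3-bis(silyloxy)diene C6=C7–C8=C9 (O6 and O8 as silyl ethers, the C11–C12 acetate arm on C7) and the enone bond C5=C10 of (S)-6-acetoxy-5-methyl-2H-pyran-3(6H)-one, itself made from a furan by Achmatowicz rearrangement.
4. Enabling feature: O6 and O8 stand 1,3 on the carbocycle, so C6–C7–C8–C9 maps onto a doubly donor-substituted diene with C9 as its nucleophilic terminus; C5 bears the carbonyl-level carbon C4 and C10 the aldehyde-level carbon C1, which together with C15 and one oxygen close the six-membered 2H-pyran-3(6H)-one ring that makes C5=C10 a locked enone; its acetal centre C1 steers the diene to one face and is erased afterwards.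
5. Ring order: pyranone (temporary) → cyclohexene by [4+2] (cis-fused, then epimerised at C5) → oxane ring opened → trans-γ-lactone closed on O6 while C8 is still a ketone.

Key step: step 6

**Remarks**

- Convention: β is the ring face of the C10 methyl group, α the face of the C10 vinyl group; "12,6α-olide" is the trans-fused γ-lactone O–C6/C7–C11–C12; "13-nor" means that C13 is still missing.
- Assumption: (4-methylfuran-2-yl)methanol (1) is bought as a catalogue building block.
- Assumption: a lipase that acylates hemiacetal 2 to the (S)-acetate is found by screening; the sense of step 2 rests on this.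

**Route**

Step 1
Reactants: 1 (4-methylfuran-2-yl)methanol
Product: 2 6-hydroxy-5-methyl-2H-pyran-3(6H)-one (racemic; configurationally labile hemiacetal)
Conditions: mCPBA, CH2Cl2, 0 °C
Reagents that add atoms: 3-chloroperoxybenzoic acid (mCPBA), OOC(=O)c1cccc(Cl)c1
Why: Achmatowicz rearrangement: oxidation of the furan, opening to the Z-configured keto enal and recyclisation through the primary hydroxyl should give the pyranone whose enone carbons are the future C5 and C10, the hemiacetal centre (future C1) forming as a racemising mixture.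

Step 2
Reactants: 2 6-hydroxy-5-methyl-2H-pyran-3(6H)-one
Product: 3 (S)-6-acetoxy-5-methyl-2H-pyran-3(6H)-one
Conditions: immobilised Burkholderia cepacia lipase, vinyl acetate, t-BuOMe, 25 °C
Reagents that add atoms: vinyl acetate, C=COC(C)=O
Why: Lipase-catalysed enantioselective acyl transfer combined with racemisation of the unreacted hemiacetal through its open-chain keto enal (dynamic kinetic resolution) should funnel 2 into one acetate, the enzyme setting the acetal stereocentre.

Step 3
Reactants: 4 methyl 4-oxopentanoate (methyl levulinate)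
Product: 5 methyl 4-(trimethylsilyloxy)pent-3-enoate (E/Z mixture)
Conditions: Me3SiCl, Et3N, DMF, 80 °C
Reagents that add atoms: chlorotrimethylsilane, C[Si](C)(C)Cl
Why: Silyl enol ether formation under equilibrating conditions should favour the more substituted C3=C4 enol ether, which fixes where the formyl carbon (future C6) will be attached; no stereocentre is formed.

Step 4
Reactants: 5 methyl 4-(trimethylsilyloxy)pent-3-enoate
Product: 7 methyl (3Z)-3-(hydroxymethylidene)-4-oxopentanoate, via keto acetal 6 (not isolated)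
Conditions: HC(OMe)3, Me3SiOTf (5 mol %), CH2Cl2, −78 °C; then 1 M HCl, THF, 25 °C
Reagents that add atoms: trimethyl orthoformate, COC(OC)OC; water, O
Why: Mukaiyama-type addition of the silyl enol ether to the dimethoxycarbenium ion forms the C6–C7 bond regiospecifically, and acid hydrolysis of acetal 6 should give the chelated Z-enol of the β-keto aldehyde; no stereocentre is formed.

Step 5
Reactants: 7 methyl (3Z)-3-(hydroxymethylidene)-4-oxopentanoate
Product: 8 methyl (3E)-4-(tert-butyldimethylsilyloxy)-3-[(tert-butyldimethylsilyloxy)methylidene]pent-4-enoate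
Conditions: t-BuMe2SiOTf (2.2 equiv), Et3N, Et2O, 0 °C
Reagents that add atoms: tert-butyldimethylsilyl trifluoromethanesulfonate, CC(C)(C)[Si](C)(C)OS(=O)(=O)C(F)(F)F
Why: O-Silylation of the formyl enol and soft enolisation/silylation of the methyl ketone (only C9 carries α-hydrogens) should give the 1,3-bis(silyloxy)diene, the push–pull enol ether settling in the E geometry (silyloxy anti to C8) that the cycloaddition needs.

Step 6
Reactants: 3 (S)-6-acetoxy-5-methyl-2H-pyran-3(6H)-one; 8 methyl (3E)-4-(tert-butyldimethylsilyloxy)-3-[(tert-butyldimethylsilyloxy)methylidene]pent-4-enoate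
Product: 9 methyl 2-[(1S)-1-acetoxy-5,7-bis(tert-butyldimethylsilyloxy)-8a-methyl-4-oxo-3,4,4a,5,8,8a-hexahydro-1H-isochromen-6-yl]acetate (cis-fused; 1-OAc/4a-H/8a-CH3 on one face; 5-OSi on the other)
Conditions: PhMe, 110 °C, sealed tube, 2,6-di-tert-butyl-4-methylphenol (cat.)
Reagents that add atoms: none
Why: Concerted but asynchronous normal-electron-demand [4+2] cycloaddition (Diels–Alder reaction); the closest known reaction type is the addition of 1-oxy-3-silyloxybutadienes to the enone of 6-acyloxy- or 6-alkoxy-2H-pyran-3(6H)-ones and to 3-methylcycloalk-2-enones. One ring is closed, the cyclohexene C5–C6–C7=C8–C9–C10, by suprafacial addition across the ring-locked enone bond, so the ring fusion must be cis. Regiochemistry: both oxygen donors (O6 and O8) raise the HOMO coefficient at the CH2 terminus C9, which bonds to the enone β-carbon C10 (largest LUMO coefficient) and leaves C6 to bond to the α-carbon C5. C10 is set by attack on the enone face anti to the pseudo-axial anomeric acetoxy group at C1 (substrate control from the (S)-centre), C5 follows from the cis addition, and C6 is set by the endo transition state (diene under the ketone), which places the outside 6-silyloxy group cis to the C4 carbonyl carbon. The step needs enough reactivity at a β,β-disubstituted enone carbon, which the doubly donor-activated, 2-substituted (s-cis-biased) diene and the inductive activation of the enone by the ring oxygen and the acetoxy group should supply. The C5 configuration of 9 is the wrong one by design and is corrected in step 7; C1 is erased in step 8.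

Step 7
Reactants: 9 cis-fused cycloadduct
Product: 10 methyl 2-[5,7-bis(tert-butyldimethylsilyloxy)-1-hydroxy-8a-methyl-4-oxo-3,4,4a,5,8,8a-hexahydro-1H-isochromen-6-yl]acetate (trans-fused; 4a-H and 5-OSi on the face opposite to 8a-CH3; lactol anomers)
Conditions: K2CO3 (0.3 equiv), MeOH, 0 °C
Reagents that add atoms: none
Why: Base-catalysed methanolysis removes the anomeric acetate and reversible enolisation of the C4 ketone should epimerise C5 to the thermodynamically preferred trans ring fusion (C4 and O6 equatorial; the axial C10 methyl meets no syn-axial hydrogen in the oxane ring), the C5 enolate being reprotonated by methanol much faster than it can expel the equatorial, poorly aligned 6-silyloxy group.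

Step 8
Reactants: 10 trans-fused keto lactol
Product: 11 methyl 2-[2,6-bis(tert-butyldimethylsilyloxy)-4-ethenyl-5-(3-hydroxyprop-1-en-2-yl)-4-methylcyclohex-1-en-1-yl]acetate (10β-CH3; 10α-vinyl; 5β-alkenyl; 6α-OSi)
Conditions: Ph3PCH3Br, KOt-Bu, THF, 0 → 45 °C
Reagents that add atoms: methyltriphenylphosphonium bromide, C[P+](c1ccccc1)(c1ccccc1)c1ccccc1.[Br-]
Why: Twofold Wittig methylenation: the C4 ketone gives the C4=C3 methylene and the lactol, through its open aldehyde form, gives the C1=C2 vinyl group and frees O15–H, so one operation unmasks both alkenyl substituents; no stereocentre is touched and C5 can no longer epimerise.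

Step 9
Reactants: 11 bis(silyl) diene alcohol
Product: 13 15-hydroxy-8-oxo-13-norelema-1,3-dien-12,6α-olide (5α-H; 6β-H; 7α-H; 10β-CH3), via hydroxy keto ester 12 (not isolated)
Conditions: aq. HF (48%), MeCN, 0 → 25 °C; then TsOH·H2O (cat.), PhMe, 40 °C
Reagents that add atoms: none
Why: Protodesilylation cleaves the silyl enol ether and the secondary silyl ether, C7 is protonated under equilibrating conditions so that the acetate arm becomes equatorial (trans to O6), and acid-catalysed lactonisation can engage only the 6α-hydroxyl because C8 is still a ketone, which should give the trans-fused γ-lactone.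

Step 10
Reactants: 13 keto lactone
Product: 14 8α,15-dihydroxy-13-norelema-1,3-dien-12,6α-olide
Conditions: SmI2 (2.5 equiv), THF/MeOH, −78 → −20 °C
Reagents that add atoms: none
Why: Electron-transfer (ketyl) reduction with a proton donor should give the thermodynamically preferred equatorial 8α-alcohol, because an axial oxygen at C8 would be syn-axial to the C10 methyl group, whereas hydride reagents would attack the open α face and give the axial epimer.

Step 11
Reactants: 14 diol lactone
Product: 15 15-(tert-butyldimethylsilyloxy)-8α-hydroxy-13-norelema-1,3-dien-12,6α-olide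
Conditions: t-BuMe2SiCl, imidazole, CH2Cl2, 0 °C
Reagents that add atoms: tert-butyldimethylsilyl chloride, CC(C)(C)[Si](C)(C)Cl
Why: Sterically controlled selective silylation of the primary allylic hydroxyl over the hindered secondary one.

Step 12
Reactants: 15 mono-silyl ether
Product: 16 15-(tert-butyldimethylsilyloxy)-8α-(triethylsilyloxy)-13-norelema-1,3-dien-12,6α-olide
Conditions: Et3SiOTf, 2,6-lutidine, CH2Cl2, −78 °C
Reagents that add atoms: triethylsilyl trifluoromethanesulfonate, CC[Si](CC)(CC)OS(=O)(=O)C(F)(F)F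
Why: Silyl protection of the 8α-hydroxyl, so that no alkoxide can attack the lactone carbonyl (translactonisation) or the new methylene group in the next step.

Step 13
Reactants: 16 bis(silyl) lactone
Product: 19 15-(tert-butyldimethylsilyloxy)-8α-(triethylsilyloxy)elema-1,3,11(13)-trien-12,6α-olide, via Mannich base 17 (not isolated), via ammonium iodide 18 (not isolated)
Conditions: LiN(i-Pr)2, THF, −78 °C; CH2=NMe2+ I−, −78 → 0 °C; then MeI, MeOH, 25 °C; then NaHCO3 (aq), CH2Cl2
Reagents that add atoms: N,N-dimethylmethyleneiminium iodide, C=[N+](C)C.[I-] (its CH2 stays); iodomethane, CI (adds CH3 to 18 only; it leaves again with the amine)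
Why: α-Methylenation of the lactone: the lithium enolate is aminomethylated (Mannich reaction), N-methylation gives salt 18 and mild base induces E1cB (Hofmann-type) elimination to the exocyclic C11=C13 alkene, the C11 stereocentre of 17 being lost again.

Step 14
Reactants: 19 α-methylene lactone bis(silyl ether)
Product: 20 15-(tert-butyldimethylsilyloxy)-8α-hydroxyelema-1,3,11(13)-trien-12,6α-olide
Conditions: pyridinium p-toluenesulfonate (cat.), MeOH/CH2Cl2, 0 °C
Reagents that add atoms: none
Why: Acid-catalysed methanolysis should cleave the much more labile secondary triethylsilyl ether while the primary tert-butyldimethylsilyl ether survives.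

Step 15
Reactants: 21 (R)-4-hydroxydihydrofuran-2(3H)-one ((R)-3-hydroxy-γ-butyrolactone)
Product: 24 (R)-4-hydroxy-3-methylidenedihydrofuran-2(3H)-one, via Mannich base 22 (not isolated), via ammonium iodide 23 (not isolated)
Conditions: LiN(i-Pr)2 (2.2 equiv), THF, −78 °C; CH2=NMe2+ I−, −78 → 0 °C; then MeI, MeOH, 25 °C; then NaHCO3 (aq)
Reagents that add atoms: N,N-dimethylmethyleneiminium iodide, C=[N+](C)C.[I-] (its CH2 stays); iodomethane, CI (adds CH3 to 23 only; it leaves again with the amine)
Why: The alkoxide–enolate dianion of the β-hydroxy lactone is aminomethylated at C3 (Mannich reaction; the alkoxide is no leaving group, so no β-elimination) and methylation/E1cB elimination of trimethylamine should give the α-methylene lactone, the carbinol stereocentre coming unchanged from the chiral pool.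

Step 16
Reactants: 24 (R)-4-hydroxy-3-methylidenedihydrofuran-2(3H)-one
Product: 25 methyl 2-[(4R)-2,2-dimethyl-1,3-dioxolan-4-yl]prop-2-enoate
Conditions: 2,2-dimethoxypropane, MeOH, TsOH·H2O (cat.), 25 °C
Reagents that add atoms: methanol, CO; 2,2-dimethoxypropane, COC(C)(C)OC
Why: Acid-catalysed methanolysis of the lactone is pulled forward by trapping of the liberated 1,2-diol as its acetonide (transacetalisation), the stereocentre being untouched.

Step 17
Reactants: 25 methyl 2-[(4R)-2,2-dimethyl-1,3-dioxolan-4-yl]prop-2-enoate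
Product: 26 2-[(4R)-2,2-dimethyl-1,3-dioxolan-4-yl]prop-2-enoic acid
Conditions: LiOH, THF/H2O, 0 °C; then 1 M HCl to pH 4, 0 °C
Reagents that add atoms: lithium hydroxide, [Li+].[OH-]
Why: Saponification of the methyl ester at low temperature and careful acidification should give the acid without loss of the acid-labile acetonide.

Step 18
Reactants: 20 15-(tert-butyldimethylsilyloxy)-8α-hydroxyelema-1,3,11(13)-trien-12,6α-olide; 26 2-[(4R)-2,2-dimethyl-1,3-dioxolan-4-yl]prop-2-enoic acid
Product: 27 15-(tert-butyldimethylsilyloxy)-8α-{2-[(4R)-2,2-dimethyl-1,3-dioxolan-4-yl]prop-2-enoyloxy}elema-1,3,11(13)-trien-12,6α-olide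
Conditions: 2,4,6-trichlorobenzoyl chloride, Et3N, THF, 0 °C; then 20, DMAP, PhMe, 25 °C
Reagents that add atoms: none
Why: Yamaguchi esterification (mixed anhydride, then DMAP acyl transfer) acylates the only free hydroxyl, the hindered equatorial 8α-OH, with retention at C8 and at the side-chain stereocentre.

Step 19
Reactants: 27 protected ester
Product: 28 8α-[(3R)-3,4-dihydroxy-2-methylidenebutanoyloxy]-15-hydroxyelema-1,3,11(13)-trien-12,6α-olide (target, CNP0234188.1)
Conditions: AcOH/THF/H2O (3:1:1), 40 °C
Reagents that add atoms: none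
Why: Mild aqueous acid hydrolysis should remove the acetonide and the primary allylic silyl ether in one operation without touching the lactone or the acrylate ester.

**Compound list**

1 | (4-methylfuran-2-yl)methanol | Cc1coc(CO)c1 | starting material
2 | 6-hydroxy-5-methyl-2H-pyran-3(6H)-one (racemic hemiacetal) | CC1=CC(=O)COC1O | intermediate
3 | (S)-6-acetoxy-5-methyl-2H-pyran-3(6H)-one | CC1=CC(=O)CO[C@H]1OC(C)=O | intermediate
4 | methyl 4-oxopentanoate | COC(=O)CCC(C)=O | starting material
5 | methyl 4-(trimethylsilyloxy)pent-3-enoate (E/Z mixture) | COC(=O)CC=C(C)O[Si](C)(C)C | intermediate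
6 | methyl 3-(dimethoxymethyl)-4-oxopentanoate | COC(=O)CC(C(OC)OC)C(C)=O | intermediate (not isolated)
7 | methyl (3Z)-3-(hydroxymethylidene)-4-oxopentanoate | CC(=O)/C(CC(=O)OC)=C\O | intermediate
8 | methyl (3E)-4-(tert-butyldimethylsilyloxy)-3-[(tert-butyldimethylsilyloxy)methylidene]pent-4-enoate | C=C(O[Si](C)(C)C(C)(C)C)/C(CC(=O)OC)=C/O[Si](C)(C)C(C)(C)C | intermediate
9 | cis-fused cycloadduct: methyl 2-[(1S)-1-acetoxy-5,7-bis(tert-butyldimethylsilyloxy)-8a-methyl-4-oxo-3,4,4a,5,8,8a-hexahydro-1H-isochromen-6-yl]acetate; 1-OAc, 4a-H and 8a-CH3 on one face, 5-OSi on the other | CC(=O)O[C@@H]1OCC(=O)[C@H]2[C@@H](O[Si](C)(C)C(C)(C)C)C(CC(=O)OC)=C(O[Si](C)(C)C(C)(C)C)C[C@@]12C | intermediate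
10 | trans-fused keto lactol: methyl 2-[5,7-bis(tert-butyldimethylsilyloxy)-1-hydroxy-8a-methyl-4-oxo-3,4,4a,5,8,8a-hexahydro-1H-isochromen-6-yl]acetate; 4a-H and 5-OSi opposite to 8a-CH3; anomer mixture | OC1OCC(=O)[C@@H]2[C@@H](O[Si](C)(C)C(C)(C)C)C(CC(=O)OC)=C(O[Si](C)(C)C(C)(C)C)C[C@@]12C | intermediate
11 | methyl 2-[2,6-bis(tert-butyldimethylsilyloxy)-4-ethenyl-5-(3-hydroxyprop-1-en-2-yl)-4-methylcyclohex-1-en-1-yl]acetate (10β-CH3, 10α-vinyl, 5β-alkenyl, 6α-OSi) | C=C[C@]1(C)CC(O[Si](C)(C)C(C)(C)C)=C(CC(=O)OC)[C@H](O[Si](C)(C)C(C)(C)C)[C@H]1C(=C)CO | intermediate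
12 | methyl 2-[4-ethenyl-2-hydroxy-3-(3-hydroxyprop-1-en-2-yl)-4-methyl-6-oxocyclohexyl]acetate (6α-OH, 7β-CH2CO2Me, 5β-alkenyl, 10β-CH3) | C=C[C@]1(C)CC(=O)[C@@H](CC(=O)OC)[C@H](O)[C@H]1C(=C)CO | intermediate (not isolated)
13 | 15-hydroxy-8-oxo-13-norelema-1,3-dien-12,6α-olide | C=C[C@]1(C)CC(=O)[C@H]2CC(=O)O[C@@H]2[C@H]1C(=C)CO | intermediate
14 | 8α,15-dihydroxy-13-norelema-1,3-dien-12,6α-olide | C=C[C@]1(C)C[C@H](O)[C@H]2CC(=O)O[C@@H]2[C@H]1C(=C)CO | intermediate
15 | 15-(tert-butyldimethylsilyloxy)-8α-hydroxy-13-norelema-1,3-dien-12,6α-olide | C=C[C@]1(C)C[C@H](O)[C@H]2CC(=O)O[C@@H]2[C@H]1C(=C)CO[Si](C)(C)C(C)(C)C | intermediate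
16 | 15-(tert-butyldimethylsilyloxy)-8α-(triethylsilyloxy)-13-norelema-1,3-dien-12,6α-olide | C=C[C@]1(C)C[C@H](O[Si](CC)(CC)CC)[C@H]2CC(=O)O[C@@H]2[C@H]1C(=C)CO[Si](C)(C)C(C)(C)C | intermediate
17 | 13-(dimethylamino)-15-(tert-butyldimethylsilyloxy)-8α-(triethylsilyloxy)elema-1,3-dien-12,6α-olide (C11 epimers) | C=C[C@]1(C)C[C@H](O[Si](CC)(CC)CC)[C@H]2C(CN(C)C)C(=O)O[C@@H]2[C@H]1C(=C)CO[Si](C)(C)C(C)(C)C | intermediate (not isolated)
18 | 13-(trimethylammonio) analogue of 17, iodide | C=C[C@]1(C)C[C@H](O[Si](CC)(CC)CC)[C@H]2C(C[N+](C)(C)C)C(=O)O[C@@H]2[C@H]1C(=C)CO[Si](C)(C)C(C)(C)C.[I-] | intermediate (not isolated)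
19 | 15-(tert-butyldimethylsilyloxy)-8α-(triethylsilyloxy)elema-1,3,11(13)-trien-12,6α-olide | C=C[C@]1(C)C[C@H](O[Si](CC)(CC)CC)[C@H]2C(=C)C(=O)O[C@@H]2[C@H]1C(=C)CO[Si](C)(C)C(C)(C)C | intermediate
20 | 15-(tert-butyldimethylsilyloxy)-8α-hydroxyelema-1,3,11(13)-trien-12,6α-olide | C=C[C@]1(C)C[C@H](O)[C@H]2C(=C)C(=O)O[C@@H]2[C@H]1C(=C)CO[Si](C)(C)C(C)(C)C | intermediate
21 | (R)-4-hydroxydihydrofuran-2(3H)-one | O=C1C[C@@H](O)CO1 | starting material
22 | (4R)-3-[(dimethylamino)methyl]-4-hydroxydihydrofuran-2(3H)-one (C3 epimers) | CN(C)CC1[C@@H](O)COC1=O | intermediate (not isolated)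
23 | [(4R)-4-hydroxy-2-oxooxolan-3-yl]methyl(trimethyl)ammonium iodide | C[N+](C)(C)CC1[C@@H](O)COC1=O.[I-] | intermediate (not isolated)
24 | (R)-4-hydroxy-3-methylidenedihydrofuran-2(3H)-one | C=C1[C@@H](O)COC1=O | intermediate
25 | methyl 2-[(4R)-2,2-dimethyl-1,3-dioxolan-4-yl]prop-2-enoate | C=C(C(=O)OC)[C@@H]1COC(C)(C)O1 | intermediate
26 | 2-[(4R)-2,2-dimethyl-1,3-dioxolan-4-yl]prop-2-enoic acid | C=C(C(=O)O)[C@@H]1COC(C)(C)O1 | intermediate
27 | 15-(tert-butyldimethylsilyloxy)-8α-{2-[(4R)-2,2-dimethyl-1,3-dioxolan-4-yl]prop-2-enoyloxy}elema-1,3,11(13)-trien-12,6α-olide | C=C[C@]1(C)C[C@H](OC(=O)C(=C)[C@@H]3COC(C)(C)O3)[C@H]2C(=C)C(=O)O[C@@H]2[C@H]1C(=C)CO[Si](C)(C)C(C)(C)C | intermediate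
28 | 8α-[(3R)-3,4-dihydroxy-2-methylidenebutanoyloxy]-15-hydroxyelema-1,3,11(13)-trien-12,6α-olide | C=C[C@]1(C)C[C@H](OC(=O)C(=C)[C@@H](O)CO)[C@H]2C(=C)C(=O)O[C@@H]2[C@H]1C(=C)CO | target

**Step count and risks**

Total step count: 19. Longest linear sequence: 14 steps (steps 3–14, 18 and 19, from methyl 4-oxopentanoate).

Steps most likely to fail:

1. Step 6 (key cycloaddition). Bond formation at the β,β-disubstituted enone carbon may be too slow, so that thermal decomposition of the bis(silyloxy)diene or loss of the anomeric acetate outruns it; incomplete endo or facial selection would show up as isomer mixtures at C6 or C10. Fallback: the enone is activated as its α-bromo derivative. From 3, Br2 and then pyridine should give (S)-6-acetoxy-4-bromo-5-methyl-2H-pyran-3(6H)-one F1. Its [4+2] reaction with 8, with the same sense of regio-, facial and endo selection and at lower temperature, should give the 4a-bromo cycloadduct F2 and still forms both ring bonds in one operation. Bu3SnH with azobisisobutyronitrile removes the bromine with hydrogen delivery anti to the angular methyl group and should give the trans-fused keto acetate F3. F3 is deacetylated under the conditions of step 7 and comes back to the route at 10.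

2. Step 2 (enzymatic acylation). The lipase may discriminate the enantiomers of the 5-methyl-substituted hemiacetal poorly, which would erode the only source of absolute configuration for C10. Fallback: from 2, chemical acetylation (Ac2O, pyridine, DMAP) gives the racemic acetate F4. The enantiomers are separated by preparative chromatography on a chiral stationary phase. The (R)-acetate is methanolysed (K2CO3 cat., MeOH) back to the racemising hemiacetal 2 and recycled. The fallback returns to the route at 3.

3. Step 10 (C8 reduction). Thermodynamic control in the electron-transfer reduction may be incomplete (epimer mixture at C8), or the β-acyloxy ketone/lactone may be over-reduced. Fallback: from 13, LiBH(s-Bu)3 (THF, −78 °C, acetic acid quench) attacks the open α face and should give the axial 8β-alcohol F5 selectively. t-BuMe2SiCl/imidazole gives its C15 silyl ether F6. Mitsunobu inversion with 4-nitrobenzoic acid (PPh3, diisopropyl azodicarboxylate) gives the 8α-(4-nitrobenzoate) F7. NaN3 in MeOH removes the nitrobenzoate and returns the sequence at 15.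

Further compounds
F1 | step 6 | (S)-6-acetoxy-4-bromo-5-methyl-2H-pyran-3(6H)-one | CC1=C(Br)C(=O)CO[C@H]1OC(C)=O
F2 | step 6 | 4a-bromo analogue of cycloadduct 9 (cis-fused; bromine in place of 4a-H) | CC(=O)O[C@@H]1OCC(=O)[C@@]2(Br)[C@@H](O[Si](C)(C)C(C)(C)C)C(CC(=O)OC)=C(O[Si](C)(C)C(C)(C)C)C[C@@]12C
F3 | step 6 | trans-fused keto acetate (4a-epimer of 9) | CC(=O)O[C@@H]1OCC(=O)[C@@H]2[C@@H](O[Si](C)(C)C(C)(C)C)C(CC(=O)OC)=C(O[Si](C)(C)C(C)(C)C)C[C@@]12C
F4 | step 2 | racemic 6-acetoxy-5-methyl-2H-pyran-3(6H)-one | CC1=CC(=O)COC1OC(C)=O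
F5 | step 10 | 8β,15-dihydroxy-13-norelema-1,3-dien-12,6α-olide | C=C[C@]1(C)C[C@@H](O)[C@H]2CC(=O)O[C@@H]2[C@H]1C(=C)CO
F6 | step 10 | 15-(tert-butyldimethylsilyloxy)-8β-hydroxy-13-norelema-1,3-dien-12,6α-olide | C=C[C@]1(C)C[C@@H](O)[C@H]2CC(=O)O[C@@H]2[C@H]1C(=C)CO[Si](C)(C)C(C)(C)C
F7 | step 10 | 15-(tert-butyldimethylsilyloxy)-8α-(4-nitrobenzoyloxy)-13-norelema-1,3-dien-12,6α-olide | C=C[C@]1(C)C[C@H](OC(=O)c3ccc(cc3)[N+](=O)[O-])[C@H]2CC(=O)O[C@@H]2[C@H]1C(=C)CO[Si](C)(C)C(C)(C)C
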